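**Retrosynthetic overview**
1. Target 8 ⇐ bis(tertiary allyl) ether 7 by a double aromatic Claisen shift; both C-prenyl groups are delivered from oxygen (7-O → C8, 4'-O → C5').
2. 7 ⇐ 3-O-methylquercetin 5 + carbonate 6 by a site-selective twofold Pd-catalysed O-(1,1-dimethylallyl)ation; this C–O bond formation is the key step and is new.
3. 5 ⇐ rutin 1: benzylate 7/3'/4'-OH while the sugar masks 3-OH, hydrolyse the sugar, O-methylate 3-OH, hydrogenolyse.
4. Ring order: rings A, C and B are all bought intact in rutin; no ring is formed in the route.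

Assumption: the target has no stereocentre and no stereogenic double bond, so it is achiral and the SMILES given is taken as the complete structure.

**Step 1**
Reactants: 1 rutin (quercetin 3-O-[α-L-rhamnopyranosyl-(1→6)-β-D-glucopyranoside])
Product: 3 7,3',4'-tri-O-benzylquercetin, via 7,3',4'-tri-O-benzylrutin 2 (not isolated)
Conditions: BnBr (3.3 equiv), K2CO3, DMF, 60 °C; filter; then conc. HCl, EtOH–H2O, 75 °C
Reagents that add atoms: benzyl bromide, BrCc1ccccc1
Why: Williamson etherification reaches only the three acidic phenols (7, 4', 3') because the 3-OH is glycosylated and the 5-OH is hydrogen-bonded to C4=O, and acid-catalysed glycoside hydrolysis then frees the 3-OH; no stereocentre is formed.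

**Step 2**
Reactants: 3 7,3',4'-tri-O-benzylquercetin
Product: 4 7,3',4'-tri-O-benzyl-3-O-methylquercetin
Conditions: MeI (1.3 equiv), K2CO3, DMF, 25 °C
Reagents that add atoms: iodomethane, CI
Why: Williamson O-methylation of the enolic 3-OH, the only reactive hydroxyl left, since the chelated 5-OH is not alkylated at room temperature with near-stoichiometric MeI.

**Step 3**
Reactants: 4 7,3',4'-tri-O-benzyl-3-O-methylquercetin
Product: 5 3-O-methylquercetin (5,7,3',4'-tetrahydroxy-3-methoxyflavone)
Conditions: H2 (1 atm), Pd/C (10 wt%), THF–MeOH, 25 °C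
Reagents that add atoms: none
Why: Catalytic hydrogenolysis cleaves the three benzyl aryl ethers and leaves the methyl ether and the tetrasubstituted C2=C3 bond of the flavone untouched.

**Step 4**
Reactants: 5 3-O-methylquercetin; 6 tert-butyl 2-methylbut-3-en-2-yl carbonate
Product: 7 7,4'-bis-O-(2-methylbut-3-en-2-yl)-3-O-methylquercetin
Conditions: 6 (2.1 equiv, slow addition), Pd(PPh3)4 (5 mol%), THF, 4 Å MS, 0 °C, no added base; filter cold through Et3N-washed SiO2
Reagents that add atoms: none
Why: Proposed new method: a base-free, acidity-gated twofold Tsuji–Trost O-allylation of a fully unprotected tetrahydroxyflavone, in which zerovalent palladium ionises 6 to a cationic π-(1,1-dimethylallyl) complex of divalent palladium with loss of CO2 and release of exactly one tert-butoxide per turnover, so that this base deprotonates only the most acidic phenol still present (7-OH, pKa about 7.5, then 4'-OH, about 8.5, while the 3'-OH near 10 and the chelated 5-OH stay protonated when 6 is dosed to 2.1 equiv) and the phenoxide attacks the more substituted allyl terminus under kinetic control at 0 °C to give the tertiary aryl ethers; the closest known reaction type is the Pd-catalysed O-(1,1-dimethylallyl)ation of simple phenols and hydroxyxanthones with this carbonate, which to my knowledge has not been used to tell several free phenols of a flavonoid apart by acidity.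

**Step 5**
Reactants: 7 7,4'-bis-O-(2-methylbut-3-en-2-yl)-3-O-methylquercetin
Product: 8 5,7,3',4'-tetrahydroxy-3-methoxy-8,5'-diprenylflavone
Conditions: PhNEt2 (degassed), 130 °C, Ar
Reagents that add atoms: none
Why: Two independent aromatic Claisen ([3,3]-sigmatropic) rearrangements invert each tertiary allyl group into a normal prenyl group, on ring B at C5' (the only free ortho carbon, C3' carries OH) and on ring A at C8 (the expected major site for 7-allyloxy-5-hydroxyflavones, with the C6 isomer as a separable minor product), and tautomerisation restores both phenols; no stereocentre is formed.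

**Compound list**
1 | rutin (quercetin 3-O-[α-L-rhamnopyranosyl-(1→6)-β-D-glucopyranoside]) | C[C@@H]1O[C@@H](OC[C@H]2O[C@@H](Oc3c(-c4ccc(O)c(O)c4)oc4cc(O)cc(O)c4c3=O)[C@H](O)[C@@H](O)[C@@H]2O)[C@H](O)[C@H](O)[C@H]1O | starting material
2 | 7,3',4'-tri-O-benzylrutin | C[C@@H]1O[C@@H](OC[C@H]2O[C@@H](Oc3c(-c4ccc(OCc5ccccc5)c(OCc5ccccc5)c4)oc4cc(OCc5ccccc5)cc(O)c4c3=O)[C@H](O)[C@@H](O)[C@@H]2O)[C@H](O)[C@H](O)[C@H]1O | intermediate
3 | 7,3',4'-tri-O-benzylquercetin | O=c1c(O)c(-c2ccc(OCc3ccccc3)c(OCc3ccccc3)c2)oc2cc(OCc3ccccc3)cc(O)c12 | intermediate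
4 | 7,3',4'-tri-O-benzyl-3-O-methylquercetin | COc1c(-c2ccc(OCc3ccccc3)c(OCc3ccccc3)c2)oc2cc(OCc3ccccc3)cc(O)c2c1=O | intermediate
5 | 3-O-methylquercetin (5,7,3',4'-tetrahydroxy-3-methoxyflavone) | COc1c(-c2ccc(O)c(O)c2)oc2cc(O)cc(O)c2c1=O | intermediate
6 | tert-butyl 2-methylbut-3-en-2-yl carbonate | C=CC(C)(C)OC(=O)OC(C)(C)C | starting material
7 | 7,4'-bis-O-(2-methylbut-3-en-2-yl)-3-O-methylquercetin (5,3'-dihydroxy-3-methoxy-7,4'-bis(1,1-dimethylallyloxy)flavone) | COc1c(-c2ccc(OC(C)(C)C=C)c(O)c2)oc2cc(OC(C)(C)C=C)cc(O)c2c1=O | intermediate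
8 | 5,7,3',4'-tetrahydroxy-3-methoxy-8,5'-diprenylflavone | COc1c(-c2cc(O)c(O)c(CC=C(C)C)c2)oc2c(CC=C(C)C)c(O)cc(O)c2c1=O | target

**Step count**
Total steps: 5. Longest linear sequence: 5 (1 → 3 → 4 → 5 → 7 → 8); the route is fully linear, with 6 entering at step 4.

**Three steps most likely to fail**

Step 4 (the proposed new step). Risks are alkylation at 3'-OH instead of or in addition to 4'-OH, palladium-mediated equilibration of the tertiary ethers to linear prenyl ethers (fastest at the acidic 7-position), and C-allylation of ring A. The fallback uses known chemistry and avoids π-allyl intermediates. It sets out from 5, which is alkylated with 3-chloro-3-methylbut-1-yne (2.2 equiv, K2CO3, KI, acetone, 60 °C) to give 7,4'-bis-O-(2-methylbut-3-yn-2-yl)-3-O-methylquercetin F1. Semi-hydrogenation of both alkynes with H2 over Lindlar catalyst (Pd/CaCO3 poisoned with Pb(OAc)2, quinoline, EtOAc, 25 °C) then comes back to the route at 7.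

Step 5. Risks are partial migration to C6 on ring A, ionisation of the tertiary ethers with loss of isoprene back to 5, and cyclisation of the ortho-prenyl phenols to chromans if traces of acid are present. The fallback replaces the labile tertiary ethers by primary allyl ethers and installs the methyl groups afterwards. It sets out from 5, which is allylated with allyl bromide (2.1 equiv, K2CO3, acetone, 55 °C) to give 7,4'-di-O-allyl-3-O-methylquercetin F2. Heating in PhNEt2 at 190 °C (aromatic Claisen rearrangement, with C8 the classical site for 7-allyloxy-5-hydroxyflavones) gives 8,5'-diallyl-3-O-methylquercetin F3. Olefin cross-metathesis of both allyl groups with 2-methylbut-2-ene (used as co-solvent) and the second-generation Grubbs catalyst RuCl2(=CHPh)(PCy3)(H2IMes) in CH2Cl2 at 40 °C comes back to the route at 8.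

Step 1. Risks are incomplete benzylation at 3'-OH, over-benzylation at 5-OH or on the sugar, and a messy one-flask hydrolysis. The fallback removes the sugar first and protects the catechol as a ketal. It sets out from 1, which is hydrolysed (aq. HCl, EtOH, reflux) to quercetin F4. Heating with Ph2CCl2 in Ph2O at 175 °C gives 3',4'-O-diphenylmethylenequercetin F5. The most acidic remaining phenol is benzylated (BnBr 1.1 equiv, K2CO3, DMF, 25 °C) to 7-O-benzyl-3',4'-O-diphenylmethylenequercetin F6. Methylation of the 3-OH (MeI, K2CO3, DMF) gives 7-O-benzyl-3-O-methyl-3',4'-O-diphenylmethylenequercetin F7. Hydrogenolysis (H2, Pd/C, THF–MeOH) removes the benzyl ether and the ketal together and comes back to the route at 5.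

**Further compounds**
F1 | step 4 | 7,4'-bis-O-(2-methylbut-3-yn-2-yl)-3-O-methylquercetin | COc1c(-c2ccc(OC(C)(C)C#C)c(O)c2)oc2cc(OC(C)(C)C#C)cc(O)c2c1=O
F2 | step 5 | 7,4'-di-O-allyl-3-O-methylquercetin | COc1c(-c2ccc(OCC=C)c(O)c2)oc2cc(OCC=C)cc(O)c2c1=O
F3 | step 5 | 8,5'-diallyl-3-O-methylquercetin | COc1c(-c2cc(O)c(O)c(CC=C)c2)oc2c(CC=C)c(O)cc(O)c2c1=O
F4 | step 1 | quercetin | O=c1c(O)c(-c2ccc(O)c(O)c2)oc2cc(O)cc(O)c12
F5 | step 1 | 3',4'-O-diphenylmethylenequercetin | O=c1c(O)c(-c2ccc3OC(c4ccccc4)(c4ccccc4)Oc3c2)oc2cc(O)cc(O)c12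
F6 | step 1 | 7-O-benzyl-3',4'-O-diphenylmethylenequercetin | O=c1c(O)c(-c2ccc3OC(c4ccccc4)(c4ccccc4)Oc3c2)oc2cc(OCc3ccccc3)cc(O)c12
F7 | step 1 | 7-O-benzyl-3-O-methyl-3',4'-O-diphenylmethylenequercetin | COc1c(-c2ccc3OC(c4ccccc4)(c4ccccc4)Oc3c2)oc2cc(OCc3ccccc3)cc(O)c2c1=O
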